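**Plan**

- Retrosynthesis: the C4 ketone is read as a silyl enol ether, so the C3–C4 bond of ring C is cut first (enol ether–olefin metathesis). The O1–C2 aryl ether bond is cut next (allylic etherification), and the bond from C6 of ring A to the geranyl chain last (C-alkylation).
- Enabling feature: C4 of ring C is a ketone carbon on ring A that can be carried as a 1-silyloxyvinyl group. C3 lies next to C2, which bears O1 and the aryl ring, so C2 can be installed as a branched allylic aryl ether whose vinyl group supplies C3.
- Forward order: geranylation of ring A, asymmetric O-allylation of the less hindered phenol, MOM protection, TBS enol ether formation, closure of ring C by metathesis, acid release of the ketone and the 5-hydroxyl.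
- Stereochemistry: the only stereocentre, C2 (S), is set by the ligand in the iridium-catalysed etherification and carried through unchanged. The (E)-alkene arrives with geranyl bromide.

Key step: step 6

Assumption: the (Sa,Sc,Sc) phosphoramidite is taken to give the (S) ether, the usual sense of induction for cinnamyl carbonates with oxygen nucleophiles; if the opposite sense is found, its antipode is used.

Abbreviations: geranyl = (2E)-3,7-dimethylocta-2,6-dien-1-yl; MOM = methoxymethyl; TBS = tert-butyldimethylsilyl; primed locants refer to the acetophenone ring.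

**Step 1**
Reactants: 1 2',6'-dihydroxy-4'-methoxyacetophenone; 2 geranyl bromide
Product: 3 3'-geranyl-2',6'-dihydroxy-4'-methoxyacetophenone
Conditions: 2 (0.8 equiv), 10% aq KOH, 0 °C → rt; unreacted 1 recovered
Reagents that add atoms: none
Why: C-alkylation of an ambident phenoxide by an allylic bromide, where water hydrogen-bonds the phenoxide oxygens and steers the electrophile to the ring carbon between the hydroxy and methoxy groups; the two open ring positions are equivalent by symmetry, so only one mono-geranyl isomer can form, and the (E)-alkene of 2 is not touched by the SN2 step.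

**Step 2**
Reactants: 4 (E)-3,4-dimethoxycinnamyl alcohol
Product: 5 (E)-3-(3,4-dimethoxyphenyl)allyl methyl carbonate
Conditions: ClCO2Me, pyridine, CH2Cl2, 0 °C
Reagents that add atoms: methyl chloroformate, COC(=O)Cl
Why: O-acylation of a primary allylic alcohol with a chloroformate gives the linear carbonate used as the ionisable partner in allylic substitution.

**Step 3**
Reactants: 3 3'-geranyl-2',6'-dihydroxy-4'-methoxyacetophenone; 5 (E)-3-(3,4-dimethoxyphenyl)allyl methyl carbonate
Product: 6 2'-[(S)-1-(3,4-dimethoxyphenyl)allyloxy]-5'-geranyl-6'-hydroxy-4'-methoxyacetophenone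
Conditions: [Ir(cod)Cl]2 (2 mol%), (Sa,Sc,Sc)-(1,1'-binaphthalene-2,2'-diyl) N,N-bis(1-phenylethyl)phosphoramidite (4 mol%), pre-activated with n-PrNH2; 5 (1.2 equiv), K3PO4 (1 equiv), THF, rt
Reagents that add atoms: none
Why: Iridium-catalysed asymmetric allylic etherification, in which ionisation of the carbonate gives a π-allyl iridium complex of the cyclometalated phosphoramidite that is attacked at its aryl-substituted terminus by the phenoxide oxygen para to the geranyl group (flanked by acetyl and a ring hydrogen), while the other phenol, wedged between acetyl and geranyl and hydrogen-bonded to the ketone, should stay free; the ligand sets the (S) centre.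

**Step 4**
Reactants: 6 2'-[(S)-1-(3,4-dimethoxyphenyl)allyloxy]-5'-geranyl-6'-hydroxy-4'-methoxyacetophenone
Product: 7 2'-[(S)-1-(3,4-dimethoxyphenyl)allyloxy]-5'-geranyl-4'-methoxy-6'-(methoxymethoxy)acetophenone
Conditions: MOMCl (3 equiv), iPr2NEt (4 equiv), n-Bu4NI (cat.), CH2Cl2, 0 °C → reflux
Reagents that add atoms: chloromethyl methyl ether, COCCl
Why: Williamson-type O-alkylation of the remaining chelated phenol with an α-chloro ether, run with excess amine so that the acid-labile allylic ether is never exposed to HCl.

**Step 5**
Reactants: 7 2'-[(S)-1-(3,4-dimethoxyphenyl)allyloxy]-5'-geranyl-4'-methoxy-6'-(methoxymethoxy)acetophenone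
Product: 8 TBS enol ether of 7, 1-[1-(tert-butyldimethylsilyloxy)vinyl]-2-[(S)-1-(3,4-dimethoxyphenyl)allyloxy]-5-geranyl-4-methoxy-6-(methoxymethoxy)benzene
Conditions: TBSOTf (1.3 equiv), Et3N (2.5 equiv), CH2Cl2, −78 → 0 °C; cold NaHCO3 work-up, filtration through Et3N-deactivated silica, used at once
Reagents that add atoms: tert-butyldimethylsilyl trifluoromethanesulfonate, CC(C)(C)[Si](C)(C)OS(=O)(=O)C(F)(F)F
Why: Soft enolisation (silyl enol ether formation), in which the silyl triflate activates the ketone oxygen and triethylamine removes a proton from the acetyl methyl group, the only enolisable position, with the amine buffering the MOM acetal and the allylic ether against the Lewis acid.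

**Step 6**
Reactants: 8 TBS enol ether of 7
Product: 9 (S)-4-(tert-butyldimethylsilyloxy)-2-(3,4-dimethoxyphenyl)-6-geranyl-7-methoxy-5-(methoxymethoxy)-2H-chromene
Conditions: RuCl2(=CHPh)(H2IMes)(PCy3) (second-generation Grubbs catalyst, 10 mol% in two portions), 1,4-benzoquinone (20 mol%), degassed CH2Cl2 (0.005 M), 40 °C, argon sparge, dark; ethyl vinyl ether quench; Et3N-deactivated silica
Reagents that add atoms: none
Why: The benzylidene catalyst loads at the monosubstituted vinyl group to give a ruthenium alkylidene on the carbon next to C2, which undergoes intramolecular [2+2] cycloaddition with the 1,1-disubstituted silyl enol ether; cycloreversion of the ruthenacyclobutane forms the C3–C4 double bond and leaves Ru=CH2, which re-enters the cycle with loss of ethylene. The closest known reaction type is ene–silyl enol ether ring-closing metathesis with second-generation ruthenium catalysts, alongside the established metathesis closure of O-allyl ortho-vinylphenols to 2H-chromenes. Ring C closes as a six-membered ring by ring-closing metathesis between the C2 vinyl group and the aryl enol ether, the oxygen-bearing enol carbon becoming C4 and its methylene being expelled. No stereocentre is formed, and the (S) centre at C2 is carried through because no bond to it is made or broken. The step needs the two terminal olefins to react in preference to the two trisubstituted geranyl alkenes, which their substitution should secure, and it needs the allylic ether not to isomerise, which benzoquinone as hydride scavenger, a short reaction time at 40 °C and exclusion of light are meant to ensure.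

**Step 7**
Reactants: 9 (S)-4-(tert-butyldimethylsilyloxy)-2-(3,4-dimethoxyphenyl)-6-geranyl-7-methoxy-5-(methoxymethoxy)-2H-chromene
Product: 11 (2S)-2-(3,4-dimethoxyphenyl)-6-geranyl-5-hydroxy-7-methoxychroman-4-one (target), via 5-O-MOM flavanone 10 (not isolated)
Conditions: 3 M aq HCl, THF, 0 °C → rt (at most 35 °C), monitored and stopped at full conversion
Reagents that add atoms: none
Why: Acid-catalysed hydrolysis, in which protonation at C3 of the silyl enol ether and loss of silicon to water gives the C4 ketone within minutes, after which the peri MOM acetal, activated by hydrogen bonding to the new carbonyl, is cleaved to the 5-hydroxyl without any bond to C2 being touched.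

**Compound list**

1 | 2',6'-dihydroxy-4'-methoxyacetophenone | CC(=O)c1c(O)cc(OC)cc1O | starting material
2 | geranyl bromide, (2E)-1-bromo-3,7-dimethylocta-2,6-diene | CC(C)=CCC/C(C)=C/CBr | starting material
3 | 3'-geranyl-2',6'-dihydroxy-4'-methoxyacetophenone | CC(=O)c1c(O)cc(OC)c(C/C=C(\C)CCC=C(C)C)c1O | intermediate
4 | (E)-3,4-dimethoxycinnamyl alcohol | COc1ccc(/C=C/CO)cc1OC | starting material
5 | (E)-3-(3,4-dimethoxyphenyl)allyl methyl carbonate | COC(=O)OC/C=C/c1ccc(OC)c(OC)c1 | intermediate
6 | 2'-[(S)-1-(3,4-dimethoxyphenyl)allyloxy]-5'-geranyl-6'-hydroxy-4'-methoxyacetophenone | CC(=O)c1c(O[C@@H](C=C)c2ccc(OC)c(OC)c2)cc(OC)c(C/C=C(\C)CCC=C(C)C)c1O | intermediate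
7 | 2'-[(S)-1-(3,4-dimethoxyphenyl)allyloxy]-5'-geranyl-4'-methoxy-6'-(methoxymethoxy)acetophenone | CC(=O)c1c(O[C@@H](C=C)c2ccc(OC)c(OC)c2)cc(OC)c(C/C=C(\C)CCC=C(C)C)c1OCOC | intermediate
8 | TBS enol ether of 7 | C=C(O[Si](C)(C)C(C)(C)C)c1c(O[C@@H](C=C)c2ccc(OC)c(OC)c2)cc(OC)c(C/C=C(\C)CCC=C(C)C)c1OCOC | intermediate
9 | (S)-4-(tert-butyldimethylsilyloxy)-2-(3,4-dimethoxyphenyl)-6-geranyl-7-methoxy-5-(methoxymethoxy)-2H-chromene | COc1ccc([C@@H]2C=C(O[Si](C)(C)C(C)(C)C)c3c(cc(OC)c(C/C=C(\C)CCC=C(C)C)c3OCOC)O2)cc1OC | intermediate
10 | (2S)-2-(3,4-dimethoxyphenyl)-6-geranyl-7-methoxy-5-(methoxymethoxy)chroman-4-one | COc1ccc([C@@H]2CC(=O)c3c(cc(OC)c(C/C=C(\C)CCC=C(C)C)c3OCOC)O2)cc1OC | intermediate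
11 | (2S)-2-(3,4-dimethoxyphenyl)-6-geranyl-5-hydroxy-7-methoxychroman-4-one | COc1ccc([C@@H]2CC(=O)c3c(cc(OC)c(C/C=C(\C)CCC=C(C)C)c3O)O2)cc1OC | target

**Step count**

Total steps: 7. Longest linear sequence: 6 steps (steps 1, 3, 4, 5, 6 and 7 from 1); step 2 is a one-step side branch.

**Steps most likely to fail**

Step 6. The alkylidene may fail to engage the enol ether double bond, which is shielded by the two ortho substituents of ring A, so that the vinyl groups couple intermolecularly instead. Ruthenium hydride species may move the vinyl double bond into conjugation with the ether oxygen and destroy the C2 centre. Thermal or photochemical electrocyclic opening of the 2H-chromene may racemise C2. The fallback leaves metathesis, sets out from 7 and returns at 10. The zerovalent palladium complex Pd(PPh3)4 with morpholine in THF transfers the 1-arylallyl group to the amine and frees the phenol 1-[3-geranyl-6-hydroxy-4-methoxy-2-(methoxymethoxy)phenyl]ethanone F1, whose free hydroxyl is the one that must become O1. Me2NCH(OMe)2 in toluene at 90 °C condenses at the acetyl methyl group to the enaminone (E)-3-(dimethylamino)-1-[3-geranyl-6-hydroxy-4-methoxy-2-(methoxymethoxy)phenyl]prop-2-en-1-one F2. Acetic acid at room temperature closes ring C with loss of dimethylamine to the chromone 6-geranyl-7-methoxy-5-(methoxymethoxy)-4H-chromen-4-one F3. Enantioselective conjugate addition of 3,4-dimethoxyphenylboronic acid (Pd(OCOCF3)2 with the enantiomer of the tert-butyl pyridine–oxazoline ligand that leads to the (2S) product, NH4PF6, water, 1,2-dichloroethane, 60 °C) should then give 10, which is taken through the acid treatment of step 7.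

Step 3. The ketone-chelated phenoxide may be too poor a nucleophile. The second phenolic oxygen or a ring carbon may compete for the allyl fragment. The iridium catalyst may re-ionise the electron-rich 1-arylallyl aryl ether once formed, eroding branched selectivity and enantiomeric purity. The fallback separates the enantioselective event from the delivery of the hindered phenoxide, sets out from 5 and 3 and returns at 6. Iridium-catalysed allylic hydroxylation of 5 with KHCO3 (same [Ir(cod)Cl]2/phosphoramidite system) uses a small nucleophile and gives an alcohol that is not re-ionised, (S)-1-(3,4-dimethoxyphenyl)prop-2-en-1-ol F4. ClCO2Me and pyridine at −20 °C convert it into (S)-1-(3,4-dimethoxyphenyl)allyl methyl carbonate F5. Rhodium-catalysed allylic etherification (RhCl(PPh3)3 modified with P(OMe)3, THF, 0 °C) of F5 with 3 in the presence of LiN(SiMe3)2 (1 equiv) is stereospecific, with substitution at the carbon that carried the leaving group and net retention, and should give 6.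

Step 7. Acid may heterolyse the O1–C2 bond, which is benzylic to the 3,4-dimethoxyphenyl ring, leading through the chalcone to racemisation at C2. During the slower MOM cleavage the geranyl chain may cyclise onto the freed 5-hydroxyl. The fallback replaces the acetal by silicon so that the end-game needs no strong protic acid, sets out from 6 and returns at 11. TBSOTf (2.5 equiv) and Et3N in CH2Cl2 at −78 → 0 °C silylate both the phenol and the ketone to give the bis-silyl compound 1-[1-(tert-butyldimethylsilyloxy)vinyl]-6-(tert-butyldimethylsilyloxy)-2-[(S)-1-(3,4-dimethoxyphenyl)allyloxy]-5-geranyl-4-methoxybenzene F6. Ring-closing metathesis under the conditions of step 6 should give (S)-4,5-bis(tert-butyldimethylsilyloxy)-2-(3,4-dimethoxyphenyl)-6-geranyl-7-methoxy-2H-chromene F7. Et3N·3HF in THF at 0 °C → rt removes both silyl groups under nearly neutral conditions and gives 11 directly.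

**Further compounds**

F1 | step 6 | 1-[3-geranyl-6-hydroxy-4-methoxy-2-(methoxymethoxy)phenyl]ethanone | CC(=O)c1c(O)cc(OC)c(C/C=C(\C)CCC=C(C)C)c1OCOC
F2 | step 6 | (E)-3-(dimethylamino)-1-[3-geranyl-6-hydroxy-4-methoxy-2-(methoxymethoxy)phenyl]prop-2-en-1-one | CN(C)/C=C/C(=O)c1c(O)cc(OC)c(C/C=C(\C)CCC=C(C)C)c1OCOC
F3 | step 6 | 6-geranyl-7-methoxy-5-(methoxymethoxy)-4H-chromen-4-one | O=c1ccoc2cc(OC)c(C/C=C(\C)CCC=C(C)C)c(OCOC)c12
F4 | step 3 | (S)-1-(3,4-dimethoxyphenyl)prop-2-en-1-ol | O[C@@H](C=C)c1ccc(OC)c(OC)c1
F5 | step 3 | (S)-1-(3,4-dimethoxyphenyl)allyl methyl carbonate | COC(=O)O[C@@H](C=C)c1ccc(OC)c(OC)c1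
F6 | step 7 | 1-[1-(tert-butyldimethylsilyloxy)vinyl]-6-(tert-butyldimethylsilyloxy)-2-[(S)-1-(3,4-dimethoxyphenyl)allyloxy]-5-geranyl-4-methoxybenzene | C=C(O[Si](C)(C)C(C)(C)C)c1c(O[C@@H](C=C)c2ccc(OC)c(OC)c2)cc(OC)c(C/C=C(\C)CCC=C(C)C)c1O[Si](C)(C)C(C)(C)C
F7 | step 7 | (S)-4,5-bis(tert-butyldimethylsilyloxy)-2-(3,4-dimethoxyphenyl)-6-geranyl-7-methoxy-2H-chromene | COc1ccc([C@@H]2C=C(O[Si](C)(C)C(C)(C)C)c3c(cc(OC)c(C/C=C(\C)CCC=C(C)C)c3O[Si](C)(C)C(C)(C)C)O2)cc1OC
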